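At early times isomer of the product trailed the target: the west run read 0.3 % beside 2.7 % at 6.00 min, but 8.9 % beside 15.5 % at 20.0 min. So I took the isomer as made from target on the catalyst, pseudo-first-order in target, and assumed a rate proportional to catalyst concentration, which at fixed loading follows the charge of starting material.

common to all: free catalyst 0.1 mol%

|  | starting material | second substrate | solid reagent | temperature | remark | time |
|---|---|---|---|---|---|---|
| east | 3.3 mM | 0.50 equiv | 3 equiv | 85 °C | run made earlier |  |
| west | 30 mM | 0.50 equiv | 3 equiv | 100 °C | run made earlier |  |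
| dusk | 2.5 mM | 0.500 equiv | 3.00 equiv | 100 °C |  | 40 min |
| midnight | 15 mM | 0.500 equiv | 3.00 equiv | 100 °C |  | 40 min |
| noon | 5.0 mM | 0.500 equiv | 3.00 equiv | 100 °C |  | 40 min |
| winter | 10 mM | 0.500 equiv | 3.00 equiv | 100 °C |  | 40 min |
| summer | 20 mM | 0.500 equiv | 3.00 equiv | 100 °C |  | 40 min |

| run | time / min | target / % | isomer of the product / % | starting material / % |
|---|---|---|---|---|
| east | 3.00 | 0.7 | 0.4 | 97.1 |
| east | 6.00 | 3.4 | 0.8 | 96.5 |
| east | 12.0 | 10.4 | 2.9 | 90.8 |
| east | 20.0 | 17.9 | 1.7 | 81.5 |
| east | 40.0 | 33.5 | 5.3 | 62.1 |
| west | 1.50 | 0 | 0 | 99.7 |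
| west | 3.00 | 0.8 | 0 | 98.5 |
| west | 6.00 | 2.7 | 0.3 | 98.8 |
| west | 10.0 | 1.5 | 1.4 | 95.1 |
| west | 20.0 | 15.5 | 8.9 | 77.2 |

(standard deviation of a reading: 1 percentage point)

- solid reagent is a solid; its amount is given per volume of the solution
- the numbers in the tables scatter by 1 percentage point (one standard deviation)
- at the start none of the solid reagent is in solution

1. the flasks by share of target in all that became target or isomer of the product, highest first, at 40 min (dusk / midnight / noon / winter / summer)
2. the share of target in all that became target or isomer of the product of the flask you put first, at 40 min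
3. the share of target in all that became target or isomer of the product of the flask you put last, at 40 min

Call τ the isomerisation time, the time constant of that step. Taking target as growing about linearly up to time t, with its loss to isomer neglected, isomer over target is t/(2τ), so the share s of target is

s = 1 / (1 + t/(2τ))

What had to be known well? Time and charges are given, so τ remained. A relative error in τ reaches s multiplied by s(1 − s), which counts most near an even split. The east run stood at 85 °C, not 100 °C, so I left it out. In the west run the last isomer reading enters whole, and it is 8.9 % with a scatter of 1 percentage point. The target readings of the last interval enter averaged, and I dropped the earlier ones, none above 2.7 %. Target area of that interval over the last isomer reading gives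

τ(west) = 9.55 min

This is my isomerisation time at the west charge. Scaled inversely with the charge:

dusk: τ = 115 min, s = 85.1 %
summer: τ = 14.3 min, s = 41.7 %

So in my reckoning s falls as the charge rises, from dusk down to summer.

The forecast gave dusk > noon > winter > midnight > summer, with 84 % and 68 %, the latter higher than my 41.7 % for summer, on the ground “Dilute should be best”.

The flasks gave dusk > noon > winter > midnight > summer, with 75.0 % and 39.7 %.

    partner + catalyst intermediate A → free catalyst + target (k = 193 M⁻¹ s⁻¹, Ea = 40.0 kJ mol⁻¹)
    second substrate + free catalyst ⇌ catalyst intermediate B (K = 936 M⁻¹, k = 519 M⁻¹ s⁻¹, Ea = 49.0 kJ mol⁻¹, ΔH = −13.0 kJ mol⁻¹)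
    partner + catalyst intermediate B → free catalyst + second product (k = 3810 M⁻¹ s⁻¹, Ea = 52.0 kJ mol⁻¹)
    target + free catalyst ⇌ isomer of the product + free catalyst, rate k4*[free catalyst]*[target] forward; the back reaction follows from the equilibrium constant (K = 3.00, k = 126 M⁻¹ s⁻¹, Ea = 38.0 kJ mol⁻¹, ΔH = −32.0 kJ mol⁻¹)
    solid reagent ⇌ partner, rate k5*(cs5 - [partner]) while solid is left; crystals form when [partner] > cs5 (solubility = 6.30 mM, k = 0.00465 s⁻¹)
    starting material + free catalyst ⇌ catalyst intermediate A (K = 59.0 M⁻¹, k = 23900 M⁻¹ s⁻¹, Ea = 35.0 kJ mol⁻¹, ΔH = −65.0 kJ mol⁻¹)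
    (constants at 100 °C)

Put back through the line for s, the share of dusk asks for τ = 59.8 min, not 115 min. In dusk the forward isomerisation step alone, at 126 M⁻¹ s⁻¹ on the 90.2 % of catalyst left free, takes 58.6 min, longer than the 40 min of the run, and 6.98 % of isomer of the product stood beside 20.9 % of target. In summer, with 73.4 % free on a larger charge, it takes 9.01 min, shorter than the run, and the isomer stood at 41.7 % against 27.5 %. Scaled to the neighbour of dusk with 0.4 mol% of free catalyst, τ becomes 15.0 min and s 42.9 %, and that flask stands at 39.7 %.

All runs come from a simulation on assumed constants; scatter was added.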